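**Assumptions:** (R)-but-3-yn-2-ol, acid 5 and Grignard 9 are taken as catalogue items. The target is treated as the open hydroxy-ketone drawn in the SMILES (it can equilibrate with its cyclic hemiketal). Ring numbering for the target: O1, C2 (aryl), C3 (CH2OH), C4 (aroyl), C5 (CH2); the SMILES corresponds to (2S,3R,4R), i.e. 2,3-trans, 3,4-cis.

## Retrosynthetic overview

1. Target ⇐ cis-fused aryl furofuranone lactone + 3,4-dimethoxyphenyllithium; opening the lactone gives the aroyl and CH2OH groups already 3,4-cis.
2. Aryl lactone ⇐ bicyclic lactone methyl acetal + 3,4,5-trimethoxyphenylzinc; convex-face attack on the oxocarbenium ion sets C2 trans to C3.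
3. Lactone acetal ⇐ γ,δ-unsaturated acid by ozonolysis/reduction/acid; the γ-lactone closes first, then the THF (acetal) ring.
4. Acid ⇐ Ireland–Claisen [3,3] rearrangement of an (R,E)-allylic ester; this forms the C3–C4 bond and sets both centres by chirality transfer from the purchased carbinol.
5. Ester ⇐ (R)-but-3-yn-2-ol + triethyl orthoformate + 3-(TBSO)propanoic acid.

## Route

**Step 1**
Reactants: 1, (R)-but-3-yn-2-ol; 2, triethyl orthoformate
Product: 3, (R)-5,5-diethoxypent-3-yn-2-ol
Conditions: EtMgBr (2.2 equiv), THF, 0 °C → rt; then 2, toluene, 90 °C; aq. NH4Cl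
Reagents that add atoms: none beyond 1 and 2 (2 supplies the acetal carbon and both OEt groups)
Why: Bodroux–Chichibabin-type acetal synthesis; the alkynyl Grignard displaces one ethoxide of the orthoester, the magnesium alkoxide is inert, and the carbinol centre is untouched.

**Step 2**
Reactants: 3
Product: 4, (2R,3E)-5,5-diethoxypent-3-en-2-ol
Conditions: Red-Al, THF, 0 °C → rt; Rochelle salt work-up
Reagents that add atoms: none
Why: Alkoxide-directed trans-hydroalumination of a propargylic alcohol gives only the E-alkene; the acetal is inert to hydride and the carbinol centre is untouched.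

**Step 3**
Reactants: 4; 5, 3-[(tert-butyldimethylsilyl)oxy]propanoic acid
Product: 6, (2R,3E)-5,5-diethoxypent-3-en-2-yl 3-[(tert-butyldimethylsilyl)oxy]propanoate
Conditions: DCC, DMAP (cat.), CH2Cl2, 0 °C → rt
Reagents that add atoms: none beyond 4 and 5
Why: Steglich esterification under neutral conditions preserves the acid-labile enal acetal and the TBS ether, with no allylic transposition.

**Step 4**
Reactants: 6
Product: 7, (2R,3S,4E)-2-{[(tert-butyldimethylsilyl)oxy]methyl}-3-(diethoxymethyl)hex-4-enoic acid
Conditions: LDA, TMSCl–Et3N (in situ), THF, −78 °C → 50 °C; then aq. citric acid (pH 4)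
Reagents that add atoms: none (TMS is lost on work-up)
Why: Ireland–Claisen rearrangement. The non-chelating OTBS group gives the kinetic E(O)-enolate, which rearranges through a chair with the carbinol methyl equatorial. The C–C bond forms with 1,3-chirality transfer from the (R)-carbinol; the E-alkene/E(O)-ketene acetal pairing gives the 2,3-relationship that becomes 3,4-cis in the target.

**Step 5**
Reactants: 7
Product: 8, (3aR,6aR)-4-methoxytetrahydro-1H,3H-furo[3,4-c]furan-1-one (anomeric mixture)
Conditions: O3, CH2Cl2–MeOH, −78 °C; NaBH4, −78 → 0 °C; then HCl (from AcCl)/MeOH, rt (one flask)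
Reagents that add atoms: ozone, [O-][O+]=O (oxygen of the new CH2–O); methanol, CO (the OMe group)
Why: Ozonolysis with reductive work-up turns the propenyl group into CH2OH (acetaldehyde lost). Acid then closes the γ-lactone, removes TBS and lets the freed OH transacetalise onto the acetal (Fischer-glycosidation-type). Only the α,β-cis isomer can form the cis-fused bicycle, so the minor Claisen diastereomer is rejected here.

**Step 6**
Reactants: 8; 9, (3,4,5-trimethoxyphenyl)magnesium bromide
Product: 10, (3aR,4S,6aR)-4-(3,4,5-trimethoxyphenyl)tetrahydro-1H,3H-furo[3,4-c]furan-1-one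
Conditions: TMSBr, CH2Cl2, 0 °C; then ArZnBr (9 + ZnBr2), THF–toluene, −20 °C → rt
Reagents that add atoms: none beyond 8 and 9
Why: C-glycosylation-type arylation of an α-bromo ether via the bicyclic oxocarbenium ion. The arylzinc attacks the convex face, placing the aryl exo (trans to the C3 substituent, 4S), and does not add to the lactone.

**Step 7**
Reactants: 10; 11, 4-bromo-1,2-dimethoxybenzene
Product: 12, Magnone B, [(2S,3R,4R)-4-(3,4-dimethoxybenzoyl)-2-(3,4,5-trimethoxyphenyl)oxolan-3-yl]methanol
Conditions: 11, n-BuLi, THF, −78 °C; then 10 (1.0 equiv), −78 °C; AcOH/NH4Cl quench at −78 °C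
Reagents that add atoms: none beyond 10 and 11
Why: Aryllithium mono-addition to a γ-lactone; the lactol alkoxide resists a second addition and shields the α-centre until the cold quench. No new stereocentre is formed, and the ring fusion delivers aroyl and CH2OH cis.

## Compound list

1 | (R)-but-3-yn-2-ol | C[C@@H](O)C#C | starting material
2 | triethyl orthoformate | CCOC(OCC)OCC | starting material
3 | (R)-5,5-diethoxypent-3-yn-2-ol | C[C@@H](O)C#CC(OCC)OCC | intermediate
4 | (2R,3E)-5,5-diethoxypent-3-en-2-ol | C[C@@H](O)/C=C/C(OCC)OCC | intermediate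
5 | 3-[(tert-butyldimethylsilyl)oxy]propanoic acid | OC(=O)CCO[Si](C)(C)C(C)(C)C | starting material
6 | (2R,3E)-5,5-diethoxypent-3-en-2-yl 3-[(tert-butyldimethylsilyl)oxy]propanoate | C[C@@H](OC(=O)CCO[Si](C)(C)C(C)(C)C)/C=C/C(OCC)OCC | intermediate
7 | (2R,3S,4E)-2-{[(tert-butyldimethylsilyl)oxy]methyl}-3-(diethoxymethyl)hex-4-enoic acid | OC(=O)[C@@H](CO[Si](C)(C)C(C)(C)C)[C@@H](C(OCC)OCC)/C=C/C | intermediate
8 | (3aR,6aR)-4-methoxytetrahydro-1H,3H-furo[3,4-c]furan-1-one | O=C1[C@H]2COC(OC)[C@H]2CO1 | intermediate
9 | (3,4,5-trimethoxyphenyl)magnesium bromide | COc1cc([Mg]Br)cc(OC)c1OC | starting material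
10 | (3aR,4S,6aR)-4-(3,4,5-trimethoxyphenyl)tetrahydro-1H,3H-furo[3,4-c]furan-1-one | O=C1[C@H]2CO[C@H](c3cc(OC)c(OC)c(OC)c3)[C@H]2CO1 | intermediate
11 | 4-bromo-1,2-dimethoxybenzene | COc1ccc(Br)cc1OC | starting material
12 | Magnone B | COc1ccc(C(=O)[C@H]2CO[C@H](c3cc(OC)c(OC)c(OC)c3)[C@H]2CO)cc1OC | target

## Summary

Total steps: 7. Longest linear sequence: 7.

Steps most likely to fail, with fallbacks:

1. **Step 4 (Ireland–Claisen).** Risks are β-elimination of silyloxide from the enolate and incomplete E(O)/chair selectivity. Fallback: use the but-3-enoate ester of 4 instead, which has no β-leaving group. The α-vinyl and propenyl groups are then both cleaved in the ozonolysis/NaBH4 step, giving C5–OH and the lactone CH2O without a protecting group.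
2. **Step 6 (arylation of the lactone acetal).** Risks are elimination to the enol ether, lactone attack and imperfect exo selectivity. Fallback: bring the aryl in at step 1 by using 3,4,5-trimethoxybenzaldehyde in place of the orthoformate, with the benzylic OH carried as its methyl ether. After the rearrangement and ozonolysis, close the THF by acid-mediated benzylic SN1 etherification from C5–OH; this relies on the 2,3-trans product being favoured.
3. **Step 7 (ArLi mono-addition).** Risks are over-addition, C4 epimerisation and retro-oxa-Michael opening of the β-alkoxy ketone. Fallback: reduce 10 to the lactol with DIBAL, add 3,4-dimethoxyphenylmagnesium bromide to give the benzylic diol, then oxidise only the benzylic alcohol (MnO2 or DDQ). The ketone then appears only under neutral conditions.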